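## Structural features

The target is a 3a,4,5,7a-tetrahydro-1H-indene. A cyclopentene (C1, C2=C3, C3a, C7a) is trans-fused along C3a–C7a to a cyclohexene (C3a, C4, C5, C6=C7, C7a), with methyl groups on C1, C3, C4 and C7. Five contiguous stereocentres run C1–C7a–C3a–C4–C5. C4 (methyl, carboxyl) and C5 (ethyl, dienyl) are adjacent all-carbon quaternary centres; carboxyl and dienyl are cis to each other and to C3a–H, and the C1 methyl is cis to C7a–H. C5 carries a (1E,3E)-2-methyl-4-phenylbuta-1,3-dienyl chain. The fragile parts are the styryl diene (acid, oxidants, hydrometallating agents) and the two trisubstituted ring alkenes, which can migrate under strong acid. The carboxyl group is so shielded that it cannot be unmasked by attack at its carbonyl carbon. The real difficulty is the vicinal quaternary pair C4/C5 inside a trans-fused frame, together with absolute control. The feature used here is that C4 and C7 lie 1,4 across the six-membered ring. The carboxyl carbon on C4 and an oxygen placed on C7 are then the C(=O)–O bridge of a 2-pyrone cycloadduct, so the carbocycle is a pyrone (C4 to C7 with their alkyl groups) plus a two-carbon dienophile (C3a, C7a). The bridge oxygen on C7 sits on the face from which C5 must later receive its carbon substituent.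

## Logic of the disconnections

29 ⇒ 28. Only the O–CH3 bond is cut. The acid is carried as its methyl ester through the carbene and hydrozirconation steps, which a free acid would not tolerate. The demand is that the last step cleaves at the methyl carbon, because the carbonyl carbon lies between two fully substituted carbons.

28 ⇒ 25 + 26. The single bond between the methyl-bearing sp2 carbon and the styryl carbon is cut. Both alkene geometries then come from stereodefined partners: 26 is already E, and the other alkene comes from syn hydrometallation of an alkyne. The side chain shrinks to a propynyl group. The forward step must place the metal on the methyl-bearing alkyne carbon and spare the ester.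

25 ⇒ 22. C1–C2 and C2=C3 are cut, C2 being a one-carbon reagent. The cyclopentene opens to an acetyl group on C3a and an ethyl group on C7a, the two groups a hexenone dienophile supplies. This removes one ring and the C1 stereocentre. The carbene must choose the ethyl CH2 over other C–H bonds, so C4 is kept at the ester level at this point: a CH2–O group on C4 would offer an activated 1,5 C–H bond. This closure is only possible once the lactone bridge is open, since a trans-fused five-membered ring cannot span the eclipsed two-carbon bridge of the bicyclo[2.2.2] skeleton.

22 ⇒ 21 ⇒ 19 ⇒ 18. No skeletal bond is cut; ester, acid, alcohol and ketone are traced back to a silyl ether and a ketal. This lets the C4 arm and the ketone survive the organolithium steps. One acid treatment has to free both groups, and a neopentyl alcohol has to be oxidised beside a ketone.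

18 ⇒ 16 ⇒ 14 ⇒ 13. The alkyne–CH3 bond and the terminal alkyne carbon are removed (methylation, one-carbon homologation of an aldehyde), then the oxidation level is lowered to the primary alcohol. The side chain is reduced to a single CH2OH carbon on C5. The aldehyde has no α-hydrogen, so the forward steps carry no epimerisation risk.

13 ⇒ 11 ⇒ 10. The C5–CH2 bond is cut and the carbon reattached through oxygen to C7, with the alkene moved to C5=C6. This turns the quaternary stereocentre C5 into an sp2 carbon and places the stereochemical information on the tertiary allylic C7–O bond. The forward [2,3] shift must be suprafacial and must beat the 1,2-shift.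

10 ⇒ 9 ⇒ 8. The silyl group is removed and the C4 CH2OH carbon reconnected as a carbonyl to the C7 oxygen. The cis 1,4-diol is recognised as a reduced lactone bridge. The ketone must be masked against hydride.

8 ⇒ 7. The ketal C–O bonds are cut. The two cycloaddition partners are achiral, so this is also the point at which the racemate is split: the protecting diol is chiral and C2-symmetric, and the two ketals are diastereomers.

7 ⇒ 5 + 6. C3a–C4 and C7–C7a are cut. One cycloaddition supplies the carbocycle, the C4 quaternary centre with its carboxyl carbon, the C7 oxygen relay, the trans relation of C3a and C7a, and the ethyl group of C5 already in place. The forward step needs endo acetyl and the orientation with the acyl-bearing carbon on pyrone C3.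

5 ⇒ 4 ⇒ 3 ⇒ 1. The C4–ethyl bond (cross-coupling of the enol triflate) and the C3–methyl bond (reductive alkylation with formaldehyde) are cut, leading back to commercial 1.

## Other disconnections considered

Alternative 1: The cut is the C6=C7 double bond. In the forward direction the triene ester A2 (cyclopentene with C1, C3a and C7a in place, isopropenyl on C7a, C5 bearing ethyl and two vinyl groups) would be treated with second-generation Grubbs catalyst to give A1 with loss of ethylene.
- In favour: the ring closure is catalytic and neutral, and needs no pressure equipment. C5 is not stereogenic in A2. The three cyclopentene stereocentres are set before the key step, so no late C–H insertion is needed. On these points the alternative is equal or better.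
- Against: the two vinyl groups differ only through the neighbouring C4 centre, whose methyl and ester groups are of similar size, so group selection at C5 is expected to be weak. The catalyst must load at a neopentyl vinyl group or at a 1,1-disubstituted alkene. A2 already contains the C4–C5 bond between two fully substituted carbons, so the hardest bond is left to earlier, open-chain chemistry.
- Structure: the leftover vinyl group of A1 must still become the trisubstituted diene, which needs selective cleavage of a monosubstituted alkene beside two more electron-rich ring alkenes.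
- Mechanism: the chosen plan sets C5 by a stereospecific suprafacial shift rather than by selection between like groups.
- Step economy: no gain is expected, since the A1 end game would join the same aldehyde–alkyne–diene sequence and A2 is long to make.

Alternative 2: The cut removes the C4–carboxyl and C5–side-chain carbons together from diene A4. Dichloroketene (from trichloroacetyl chloride and Zn–Cu) would add [2+2] to C4=C5 of A4 to give cyclobutanone A3.
- In favour: A4 is what 5 and 6 give on simple heating (cycloaddition, then loss of CO2), so the early part is shared and needs no pressure; here the alternative is simpler. Both quaternary carbons form in one suprafacial step with the two new carbons necessarily cis. Ketene–diene regiochemistry puts the carbonyl carbon on the diene terminus C4, as needed. Alkoxide opening of A3 would give the C4 ester and a C5 dichloromethyl group directly, so redox economy and probably step count would be better than in the chosen plan.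
- Against: A4 has two diene termini, and the ketene would have to attack the tetrasubstituted C4=C5 rather than the less hindered C6=C7. Facial control rests on the C3a acetyl alone. The enolisable ketone must survive acid chloride and zinc salts. Hydrolysis of a neopentyl dichloromethyl group is slow. A4 is racemic as well.
- Structure and mechanism: the chosen plan keeps the C7 oxygen as a relay, which fixes both the site and the face at C5. Alternative 2 gives up this relay and must win site selectivity against sterics.

Alternative 3: The cut is C4–C5, with the carboxyl oxygen reconnected to C7, giving the trans-fused δ-lactone A6. This carries the C7 methyl and an (E)-trienyl chain on C7 and has the cyclopentene in place. LDA and chlorotrimethylsilane would give the ring ketene acetal, and a [3,3] shift would give silyl ester A5, which hydrolyses to the target on work-up.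
- In favour: a Claisen shift is well suited to joining two fully substituted carbons. The carbocycle closes in the same event, the whole side chain is present, and the acid emerges without any protecting-group or oxidation-state changes, so the end game is the shortest of all. The C7 centre could come from an enantioselective addition rather than a resolution. On these points the alternative is better.
- Against: the endocyclic ketene acetal forces a boat in which C3a–C7a is nearly eclipsed, which a trans-fused cyclopentene resists; this is the same strain that forbids closing the cyclopentene on the bridged lactone in the chosen route. A6 is a tertiary, triene-conjugated allylic ester, prone to ionisation. A6 needs a quaternary carbinol at C7 and a stereodefined triene, so the difficulty moves into the precursor.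
- Mechanism: both plans relay configuration from a C7–O bond to C5 suprafacially; they are equal on this point.
- Structure and step economy: the chosen plan makes the strained bridged arrangement by cycloaddition, where it is the natural product, and accepts a longer sequence afterwards.

Key step: step 4

Remark (locants): C1 to C7a are the 1H-indene locants of the target and are used for the corresponding atoms of all intermediates.

Remark (assumption): 5 and 6 are achiral, so 7 forms as a racemate. Absolute configuration is introduced in step 5 by separating the two ketals of (2R,3R)-butane-2,3-diol. The series drawn is taken to be the one carried on, to be confirmed crystallographically on a later intermediate. The configuration drawn for 7 maps onto C3a, C4, C7 and C7a of the target without change.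

## Steps

Step 1
Reactants: 1 4-hydroxy-6-methyl-2H-pyran-2-one
Product: 3 4-hydroxy-3,6-dimethyl-2H-pyran-2-one, via methylidene dione 2 (not isolated)
Conditions: aq. CH2O, Hantzsch ester, L-proline (cat.), CH2Cl2, rt
Reagents that add atoms: formaldehyde, C=O
Why: Three-component reductive alkylation: Knoevenagel condensation at C3, the only nucleophilic carbon of 1, gives the electrophilic methylidene dione 2, which the Hantzsch ester reduces by conjugate hydride transfer before a second molecule of 1 can add.

Step 2
Reactants: 3 4-hydroxy-3,6-dimethyl-2H-pyran-2-one
Product: 4 3,6-dimethyl-2-oxo-2H-pyran-4-yl trifluoromethanesulfonate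
Conditions: Tf2O, Et3N, CH2Cl2, −78 → 0 °C
Reagents that add atoms: trifluoromethanesulfonic anhydride, O=S(=O)(OS(=O)(=O)C(F)(F)F)C(F)(F)F
Why: O-Sulfonylation of the vinylogous acid; the C4 enol oxygen is the only acidic site.

Step 3
Reactants: 4 3,6-dimethyl-2-oxo-2H-pyran-4-yl trifluoromethanesulfonate
Product: 5 4-ethyl-3,6-dimethyl-2H-pyran-2-one
Conditions: EtMgBr, Fe(acac)3 (5 mol%), THF/NMP, −30 °C
Reagents that add atoms: ethylmagnesium bromide, CC[Mg]Br
Why: Iron-catalysed cross-coupling of an electron-poor alkenyl triflate with an alkyl Grignard reagent; at −30 °C the catalytic cycle should outrun addition of the Grignard reagent to the pyrone carbonyl, and iron catalysis tolerates alkyl groups with β-hydrogens.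

Step 4
Reactants: 5 4-ethyl-3,6-dimethyl-2H-pyran-2-one; 6 (E)-hex-3-en-2-one
Product: 7 (±)-5-acetyl-6,8-diethyl-1,4-dimethyl-2-oxabicyclo[2.2.2]oct-7-en-3-one (acetyl endo; 6-ethyl exo; racemate)
Conditions: 6 (3 equiv), CH2Cl2, 1.4 GPa, 30 °C
Reagents that add atoms: none
Why: Concerted but asynchronous [4+2] cycloaddition in which C3 to C6 of pyrone 5, held s-cis by the ring, act as the diene and the C=C of 6 as the 2π partner; the closest known reaction type is the pressure-promoted Diels–Alder addition of 2-pyrones to acrylates and enones that gives isolable 2-oxabicyclo[2.2.2]octenones. The one ring closed is the carbocycle C3a–C4–C5–C6–C7–C7a, formed intermolecularly by making C3a–C4 and C7–C7a in the same transition state, with the lactone of 5 becoming the bridge. Suprafacial addition to the (E)-alkene makes the C3a and C7a substituents trans, and suprafacial addition to the diene ties the bridgeheads C4 and C7 to one another through the bridge. The relation of C3a and C7a to the bridge comes from the endo orientation of the acetyl group (secondary overlap with the diene and the more compact transition state, which pressure favours), so acetyl ends up syn to the alkene bridge and ethyl syn to the lactone bridge. The step needs the orientation in which the acyl-bearing carbon bonds to pyrone C3; the ring carbonyl and the methyl group on C3 make C3 and the enone α-carbon the pair best able to carry the lagging bond, and this has to be confirmed on the adduct. Pressure at ambient temperature is chosen over heat so that the adduct keeps its CO2 bridge, and over Lewis acids because these bind the basic pyrone carbonyl and deactivate the diene. No element of absolute control is present, so 7 is racemic.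

Step 5
Reactants: 7 (±)-5-acetyl-6,8-diethyl-1,4-dimethyl-2-oxabicyclo[2.2.2]oct-7-en-3-one
Product: 8 6,8-diethyl-1,4-dimethyl-5-[(4R,5R)-2,4,5-trimethyl-1,3-dioxolan-2-yl]-2-oxabicyclo[2.2.2]oct-7-en-3-one (single diastereomer)
Conditions: (2R,3R)-butane-2,3-diol, i-PrOSiMe3, Me3SiOTf (cat.), CH2Cl2, −40 → −20 °C; Et3N; separation of the two ketal diastereomers (SiO2 or crystallisation)
Reagents that add atoms: (2R,3R)-butane-2,3-diol, C[C@@H](O)[C@@H](C)O
Why: Silyl triflate-catalysed dioxolane formation under cold aprotic conditions should spare the tertiary allylic lactone C–O bond and avoid CO2 loss. The diol is C2-symmetric, so no stereocentre arises at the ketal carbon and the two enantiomers of 7 give exactly two diastereomers, of which 8 is kept (classical resolution through covalent diastereomers); the ketal also shields the ketone from LiAlH4 and n-BuLi.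

Step 6
Reactants: 8 bridged lactone ketal
Product: 9 3,6-diethyl-4-(hydroxymethyl)-1,4-dimethyl-5-[(4R,5R)-2,4,5-trimethyl-1,3-dioxolan-2-yl]cyclohex-2-en-1-ol (C7 hydroxyl and C4 hydroxymethyl cis)
Conditions: LiAlH4, THF, 0 °C → rt; H2O/NaOH work-up
Reagents that add atoms: none
Why: Hydride reduction of the lactone cleaves the acyl–oxygen bond only, so the C7–O bond and the C7 configuration are untouched; the ketal is inert.

Step 7
Reactants: 9 ketal diol
Product: 10 4-{[tert-butyl(dimethyl)silyl]oxymethyl}-3,6-diethyl-1,4-dimethyl-5-[(4R,5R)-2,4,5-trimethyl-1,3-dioxolan-2-yl]cyclohex-2-en-1-ol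
Conditions: TBSCl, imidazole, DMAP (cat.), DMF, rt
Reagents that add atoms: tert-butyldimethylsilyl chloride, CC(C)(C)[Si](C)(C)Cl
Why: Selective silylation of the primary hydroxyl; the tertiary allylic alcohol does not react under these conditions.

Step 8
Reactants: 10 mono-silylated tertiary allylic alcohol
Product: 11 tributylstannylmethyl ether of 10 (C7–O–CH2SnBu3)
Conditions: KH, 18-crown-6 (cat.), THF, 0 °C; Bu3SnCH2I, 0 °C → rt
Reagents that add atoms: tributyl(iodomethyl)stannane, CCCC[Sn](CI)(CCCC)CCCC
Why: Williamson etherification of the potassium alkoxide with the reactive α-stannyl iodide, the standard entry to Still–Wittig substrates; no bond to a stereocentre is broken.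

Step 9
Reactants: 11 tributylstannylmethyl ether
Product: 13 C5-hydroxymethyl cyclohexene (C5 bears ethyl and CH2OH; C6=C7 alkene; CH2OH cis to the C4 CH2OSi arm), via lithiomethyl ether 12 (not isolated)
Conditions: n-BuLi, THF, −78 °C; aqueous quench at −78 °C
Reagents that add atoms: none
Why: Still–Wittig [2,3]-sigmatropic rearrangement: tin–lithium exchange gives the α-alkoxymethyllithium 12, which shifts through a five-membered envelope transition state. The shift is suprafacial across C7–C6=C5, so the CH2O carbon arrives on the face of C5 from which the pseudo-axial C7–O bond departs (the former lactone face), which sets C5 with ethyl on the opposite face. The cold quench is meant to suppress the 1,2-shift and silyl migration between the two primary oxygens.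

Step 10
Reactants: 13 C5-hydroxymethyl cyclohexene
Product: 14 C5 aldehyde
Conditions: Dess–Martin periodinane, NaHCO3, CH2Cl2, 0 °C → rt
Reagents that add atoms: none
Why: Dess–Martin oxidation of the neopentyl primary alcohol; the aldehyde has no α-hydrogen and cannot epimerise.

Step 11
Reactants: 14 C5 aldehyde
Product: 16 C5 ethynyl compound, via diazoalkene 15 (not isolated)
Conditions: dimethyl (1-diazo-2-oxopropyl)phosphonate, K2CO3, MeOH, 0 °C → rt
Reagents that add atoms: dimethyl (1-diazo-2-oxopropyl)phosphonate, CC(=O)C(=[N+]=[N-])P(=O)(OC)OC
Why: Seyferth–Gilbert homologation with the Ohira–Bestmann reagent; the non-enolisable aldehyde passes through diazoalkene 15 and a 1,2-hydrogen shift to the terminal alkyne under conditions that leave ketal and silyl ether alone.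

Step 12
Reactants: 16 C5 ethynyl compound
Product: 18 C5 prop-1-ynyl compound, via lithium acetylide 17 (not isolated)
Conditions: n-BuLi, THF, −78 °C; MeI, −78 °C → rt
Reagents that add atoms: iodomethane, CI
Why: Deprotonation of the terminal alkyne and SN2 methylation of the acetylide.

Step 13
Reactants: 18 C5 prop-1-ynyl compound
Product: 19 keto alcohol (C3a acetyl; C4 hydroxymethyl; may exist partly as its lactol)
Conditions: 1 M aq. HCl, THF, rt → 40 °C
Reagents that add atoms: water, O
Why: Acid hydrolysis cleaves the dioxolane and the primary silyl ether in one operation; the trisubstituted alkene and the alkyne should be stable to dilute aqueous acid at this temperature.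

Step 14
Reactants: 19 keto alcohol
Product: 21 6-acetyl-2,5-diethyl-1,4-dimethyl-2-(prop-1-yn-1-yl)cyclohex-3-ene-1-carboxylic acid, via keto aldehyde 20 (not isolated)
Conditions: Dess–Martin periodinane, NaHCO3, CH2Cl2, rt; then t-BuOH/H2O, 2-methyl-2-butene, NaH2PO4, NaClO2, rt
Reagents that add atoms: sodium chlorite, [Na+].[O-]Cl=O
Why: Dess–Martin oxidation followed in the same flask by Pinnick oxidation; both stages are neutral to weakly acidic, which avoids aldol closure of the 1,4-keto aldehyde 20, and 2-methyl-2-butene takes up the hypochlorite.

Step 15
Reactants: 21 keto acid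
Product: 22 methyl 6-acetyl-2,5-diethyl-1,4-dimethyl-2-(prop-1-yn-1-yl)cyclohex-3-ene-1-carboxylate
Conditions: Me3SiCHN2, toluene/MeOH (4:1), 0 °C → rt
Reagents that add atoms: (trimethylsilyl)diazomethane, C[Si](C)(C)C=[N+]=[N-]
Why: O-Methylation of the acid by diazomethane formed from the silyl reagent and methanol; alkylation at oxygen is insensitive to the shielding of the carboxyl carbon.

Step 16
Reactants: 22 keto methyl ester
Product: 25 methyl 5-ethyl-1,3,4,7-tetramethyl-5-(prop-1-yn-1-yl)-3a,4,5,7a-tetrahydro-1H-indene-4-carboxylate (trans-fused; C1 methyl cis to C7a–H), via diazoalkene 23 (not isolated), via alkylidene carbene 24 (not isolated)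
Conditions: Me3SiCHN2, n-BuLi, THF, −78 °C; then 22, −78 → 0 °C
Reagents that add atoms: (trimethylsilyl)diazomethane, C[Si](C)(C)C=[N+]=[N-]
Why: Lithiated trimethylsilyldiazomethane adds to the methyl ketone, Peterson-type loss of Me3SiOLi gives diazoalkene 23 and then alkylidene carbene 24, which inserts with retention into a 1,5 C–H bond (alkylidene carbene C–H insertion). The secondary C–H of the equatorial C7a ethyl group should be preferred over the primary C–H of the C4 methyl, and with C4 at the ester level no oxygen-activated C–H is within reach. C1 is set by which methylene hydrogen reacts: the transition state with the ethyl CH3 turned away from the C7 methyl (allylic 1,3-strain) gives methyl cis to C7a–H, and the trans ring fusion is inherited from 22.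

Step 17
Reactants: 25 propynyl tetrahydroindene ester; 26 [(E)-2-bromoethenyl]benzene
Product: 28 methyl 5-ethyl-1,3,4,7-tetramethyl-5-[(1E,3E)-2-methyl-4-phenylbuta-1,3-dien-1-yl]-3a,4,5,7a-tetrahydro-1H-indene-4-carboxylate, via alkenylzirconocene chloride 27 (not isolated)
Conditions: Cp2Zr(H)Cl, THF, rt → 40 °C; then 26, Pd(PPh3)4 (5 mol%), ZnCl2 (cat.), THF, rt
Reagents that add atoms: none
Why: syn-Hydrozirconation of the internal alkyne places Zr on the less hindered, methyl-bearing carbon, and 27 couples with retention to the (E)-alkenyl bromide under zerovalent palladium catalysis with ZnCl2 as transmetalation shuttle (Negishi coupling). Both diene geometries therefore come from stereospecific steps; the trisubstituted ring alkenes are too hindered to be hydrozirconated.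

Step 18
Reactants: 28 diene methyl ester
Product: 29 5-ethyl-1,3,4,7-tetramethyl-5-[(1E,3E)-2-methyl-4-phenylbuta-1,3-dien-1-yl]-3a,4,5,7a-tetrahydro-1H-indene-4-carboxylic acid (CNP0103503.1)
Conditions: n-PrSH, n-BuLi, HMPA, 0 °C → rt; then 1 M HCl
Reagents that add atoms: none
Why: SN2 dealkylation of the methyl ester by thiolate at the methyl carbon; this avoids attack at the carbonyl carbon, which is flanked by two fully substituted carbons, and leaves the diene and all stereocentres alone.

## Compound list

1 | 4-hydroxy-6-methyl-2H-pyran-2-one | CC1=CC(O)=CC(=O)O1 | starting material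
2 | 6-methyl-3-methylidene-2H-pyran-2,4(3H)-dione | C=C1C(=O)C=C(C)OC1=O | intermediate
3 | 4-hydroxy-3,6-dimethyl-2H-pyran-2-one | CC1=CC(O)=C(C)C(=O)O1 | intermediate
4 | 3,6-dimethyl-2-oxo-2H-pyran-4-yl trifluoromethanesulfonate | CC1=CC(OS(=O)(=O)C(F)(F)F)=C(C)C(=O)O1 | intermediate
5 | 4-ethyl-3,6-dimethyl-2H-pyran-2-one | CCC1=C(C)C(=O)OC(C)=C1 | intermediate
6 | (E)-hex-3-en-2-one | CC/C=C/C(C)=O | starting material
7 | (±)-5-acetyl-6,8-diethyl-1,4-dimethyl-2-oxabicyclo[2.2.2]oct-7-en-3-one, acetyl endo, 6-ethyl exo (racemate; the enantiomer carried on is drawn) | CCC1=C[C@]3(C)[C@@H](CC)[C@H](C(C)=O)[C@@]1(C)C(=O)O3 | intermediate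
8 | (2R,3R)-butanediol ketal of 7, single diastereomer | CCC1=C[C@]3(C)[C@@H](CC)[C@H](C2(C)O[C@H](C)[C@@H](C)O2)[C@@]1(C)C(=O)O3 | intermediate
9 | ketal diol (C7 tertiary allylic OH, C4 CH2OH, cis) | CCC1=C[C@](O)(C)[C@@H](CC)[C@H](C2(C)O[C@H](C)[C@@H](C)O2)[C@@]1(C)CO | intermediate
10 | C4 CH2OTBS ether of 9 | CCC1=C[C@](O)(C)[C@@H](CC)[C@H](C2(C)O[C@H](C)[C@@H](C)O2)[C@@]1(C)CO[Si](C)(C)C(C)(C)C | intermediate
11 | tributylstannylmethyl ether of 10 | CCC1=C[C@](OC[Sn](CCCC)(CCCC)CCCC)(C)[C@@H](CC)[C@H](C2(C)O[C@H](C)[C@@H](C)O2)[C@@]1(C)CO[Si](C)(C)C(C)(C)C | intermediate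
12 | lithiomethyl ether (α-alkoxymethyllithium) | CCC1=C[C@](OC[Li])(C)[C@@H](CC)[C@H](C2(C)O[C@H](C)[C@@H](C)O2)[C@@]1(C)CO[Si](C)(C)C(C)(C)C | intermediate
13 | C5-hydroxymethyl cyclohexene (C5: ethyl, CH2OH; C6=C7) | CC[C@]1(CO)C=C(C)[C@@H](CC)[C@H](C2(C)O[C@H](C)[C@@H](C)O2)[C@@]1(C)CO[Si](C)(C)C(C)(C)C | intermediate
14 | C5 aldehyde | CC[C@]1(C=O)C=C(C)[C@@H](CC)[C@H](C2(C)O[C@H](C)[C@@H](C)O2)[C@@]1(C)CO[Si](C)(C)C(C)(C)C | intermediate
15 | diazoalkene from 14 | CC[C@]1(C=C=[N+]=[N-])C=C(C)[C@@H](CC)[C@H](C2(C)O[C@H](C)[C@@H](C)O2)[C@@]1(C)CO[Si](C)(C)C(C)(C)C | intermediate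
16 | C5 ethynyl compound | CC[C@]1(C#C)C=C(C)[C@@H](CC)[C@H](C2(C)O[C@H](C)[C@@H](C)O2)[C@@]1(C)CO[Si](C)(C)C(C)(C)C | intermediate
17 | lithium acetylide of 16 | CC[C@]1(C#C[Li])C=C(C)[C@@H](CC)[C@H](C2(C)O[C@H](C)[C@@H](C)O2)[C@@]1(C)CO[Si](C)(C)C(C)(C)C | intermediate
18 | C5 prop-1-ynyl compound | CC[C@]1(C#CC)C=C(C)[C@@H](CC)[C@H](C2(C)O[C@H](C)[C@@H](C)O2)[C@@]1(C)CO[Si](C)(C)C(C)(C)C | intermediate
19 | keto alcohol | CC[C@]1(C#CC)C=C(C)[C@@H](CC)[C@H](C(C)=O)[C@@]1(C)CO | intermediate
20 | keto aldehyde | CC[C@]1(C#CC)C=C(C)[C@@H](CC)[C@H](C(C)=O)[C@@]1(C)C=O | intermediate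
21 | keto acid | CC[C@]1(C#CC)C=C(C)[C@@H](CC)[C@H](C(C)=O)[C@@]1(C)C(=O)O | intermediate
22 | keto methyl ester | CC[C@]1(C#CC)C=C(C)[C@@H](CC)[C@H](C(C)=O)[C@@]1(C)C(=O)OC | intermediate
23 | diazoalkene from 22 | CC[C@]1(C#CC)C=C(C)[C@@H](CC)[C@H](C(C)=C=[N+]=[N-])[C@@]1(C)C(=O)OC | intermediate
24 | alkylidene carbene | CC[C@]1(C#CC)C=C(C)[C@@H](CC)[C@H](C(C)=[C])[C@@]1(C)C(=O)OC | intermediate
25 | propynyl tetrahydroindene methyl ester | CC[C@]1(C#CC)C=C(C)[C@H]2[C@H](C)C=C(C)[C@@H]2[C@@]1(C)C(=O)OC | intermediate
26 | [(E)-2-bromoethenyl]benzene | Br/C=C/c1ccccc1 | starting material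
27 | alkenylzirconocene chloride (cyclopentadienyl rings drawn σ-bonded) | CC[C@]1(/C=C(C)/[Zr](Cl)(C3C=CC=C3)C3C=CC=C3)C=C(C)[C@H]2[C@H](C)C=C(C)[C@@H]2[C@@]1(C)C(=O)OC | intermediate
28 | methyl ester of the target | CC[C@]1(/C=C(C)/C=C/c2ccccc2)C=C(C)[C@H]2[C@H](C)C=C(C)[C@@H]2[C@@]1(C)C(=O)OC | intermediate
29 | CNP0103503.1 | CC[C@]1(/C=C(C)/C=C/c2ccccc2)C=C(C)[C@H]2[C@H](C)C=C(C)[C@@H]2[C@@]1(C)C(=O)O | target

Total step count: 18. Longest linear sequence: 18 steps (1 to 29); 6 and 26 are commercial and enter at steps 4 and 17.

## Least certain steps

Step 4 (key step). The most likely problem is slow bond formation between a fully substituted diene terminus and a β-substituted enone. If the reaction must be forced, endo and regiochemical preference erode and the bridge is lost as CO2. The fallback uses a smaller, more electrophilic dienophile. It sets out from 5, which is combined under the same pressure with commercial (E)-pent-2-enal to give the formyl lactone F1 (racemic). MeMgBr in THF at −78 °C adds to the aldehyde only and gives the 1-hydroxyethyl lactone F2 as a carbinol mixture. Dess–Martin oxidation of F2 returns to the route at 7.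

Step 9. The most likely problem is a 1,2-shift or simple protonation of 12 instead of the [2,3] shift, because the receiving carbon C5 lies next to quaternary C4 and the migrating origin is tertiary. The fallback replaces the five-membered by a six-membered sigmatropic transition state (Ireland–Claisen). It sets out from 10, which is acylated (KH, then (4-methoxybenzyloxy)acetyl chloride) to the glycolate ester F3. LDA and Me3SiCl, −78 °C to rt, then dilute acid, give the α-(4-methoxybenzyloxy) acid F4 with the new carbon on the same face of C5. DDQ in wet CH2Cl2 gives the α-hydroxy acid F5. Oxidative decarboxylation with Pb(OAc)4 returns to the route at 14.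

Step 16. The most likely problems are insertion into the wrong C–H bond (the C4 methyl), poor discrimination between the two methylene hydrogens at C1, or enolisation of the methyl ketone by the basic reagent. The fallback changes the carbene type to a rhodium carbenoid, whose selectivity can be tuned through the carboxylate ligands. It sets out from 22. LiHMDS and 2,2,2-trifluoroethyl trifluoroacetate give the trifluoroacetyl diketone F6 (not isolated). Diazo transfer with MsN3 and Et3N gives the diazomethyl ketone F7. Rh2(OAc)4 in CH2Cl2 closes the cyclopentanone F8 by 1,5 C–H insertion into the ethyl CH2. LDA and PhNTf2 at −78 °C give the enol triflate F9 on the CH2 side. MeMgBr with Fe(acac)3 at −30 °C returns to the route at 25.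

Step 5. The most likely problem is incomplete separation of the two ketal diastereomers, since the ketal stereocentres are one bond removed from the ring; ionisation of the tertiary allylic lactone by the silyl triflate is a second risk. The fallback separates enantiomers directly. It sets out from racemic 7, which is resolved by preparative chromatography on a chiral stationary phase (F0: no new compound). The single enantiomer is ketalised under the step 5 conditions, now without a separation, and returns to the route at 8.

Step 17. The most likely problem is slow hydrozirconation of the hindered internal alkyne, with hydride attack on the ester or regiochemical leakage competing. The fallback changes the hydrometallation. It sets out from 25: Bu3SnH with PdCl2(PPh3)2 in THF gives the (E)-alkenylstannane F10 with tin on the methyl-bearing carbon. Stille coupling with 26 (Pd2(dba)3, AsPh3, CuI, NMP, 50 °C) returns to the route at 28.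

Step 1. The most likely problem is over-reaction of the methylidene dione 2 with a second molecule of 1 to a methylene-bridged dimer before hydride transfer. The fallback traps the methylidene intermediate with a thiol. It sets out from 1: paraformaldehyde, PhSH and piperidine (cat.) in EtOH at reflux give the phenylsulfanylmethyl pyrone F11. Desulfurisation with Raney Ni in EtOH returns to the route at 3.

## Further compounds

F1 | step 4 | (±)-6,8-diethyl-5-formyl-1,4-dimethyl-2-oxabicyclo[2.2.2]oct-7-en-3-one (formyl endo) | CCC1=C[C@]3(C)[C@@H](CC)[C@H](C=O)[C@@]1(C)C(=O)O3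
F2 | step 4 | (±)-6,8-diethyl-5-(1-hydroxyethyl)-1,4-dimethyl-2-oxabicyclo[2.2.2]oct-7-en-3-one (carbinol epimers) | CCC1=C[C@]3(C)[C@@H](CC)[C@H](C(C)O)[C@@]1(C)C(=O)O3
F3 | step 9 | (4-methoxybenzyloxy)acetate ester of 10 | CCC1=C[C@](OC(=O)COCc2ccc(OC)cc2)(C)[C@@H](CC)[C@H](C2(C)O[C@H](C)[C@@H](C)O2)[C@@]1(C)CO[Si](C)(C)C(C)(C)C
F4 | step 9 | C5 α-(4-methoxybenzyloxy)acetic acid (α-centre either epimer) | CC[C@]1(C(OCc2ccc(OC)cc2)C(=O)O)C=C(C)[C@@H](CC)[C@H](C2(C)O[C@H](C)[C@@H](C)O2)[C@@]1(C)CO[Si](C)(C)C(C)(C)C
F5 | step 9 | C5 α-hydroxyacetic acid (α-centre either epimer) | CC[C@]1(C(O)C(=O)O)C=C(C)[C@@H](CC)[C@H](C2(C)O[C@H](C)[C@@H](C)O2)[C@@]1(C)CO[Si](C)(C)C(C)(C)C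
F6 | step 16 | trifluoroacetyl diketone from 22 | CC[C@]1(C#CC)C=C(C)[C@@H](CC)[C@H](C(=O)CC(=O)C(F)(F)F)[C@@]1(C)C(=O)OC
F7 | step 16 | diazomethyl ketone | CC[C@]1(C#CC)C=C(C)[C@@H](CC)[C@H](C(=O)C=[N+]=[N-])[C@@]1(C)C(=O)OC
F8 | step 16 | trans-fused cyclopentanone (C3 ketone, C1 methyl cis to C7a–H) | CC[C@]1(C#CC)C=C(C)[C@H]2[C@H](C)CC(=O)[C@@H]2[C@@]1(C)C(=O)OC
F9 | step 16 | C2=C3 enol triflate | CC[C@]1(C#CC)C=C(C)[C@H]2[C@H](C)C=C(OS(=O)(=O)C(F)(F)F)[C@@H]2[C@@]1(C)C(=O)OC
F0 | step 5 | none | none
F10 | step 17 | (E)-alkenylstannane from 25 | CC[C@]1(/C=C(C)/[Sn](CCCC)(CCCC)CCCC)C=C(C)[C@H]2[C@H](C)C=C(C)[C@@H]2[C@@]1(C)C(=O)OC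
F11 | step 1 | 4-hydroxy-6-methyl-3-[(phenylsulfanyl)methyl]-2H-pyran-2-one | CC1=CC(O)=C(CSc2ccccc2)C(=O)O1
A1 | alternative 1 | trans-fused tetrahydroindene methyl ester with ethyl and vinyl on C5 | CC[C@]1(C=C)C=C(C)[C@H]2[C@H](C)C=C(C)[C@@H]2[C@@]1(C)C(=O)OC
A2 | alternative 1 | triene ester: cyclopentene with C7a isopropenyl and C3a–C4(Me)(CO2Me)–C(Et)(vinyl)2 | C=CC(CC)(C=C)[C@](C)(C(=O)OC)[C@H]1C(C)=C[C@@H](C)[C@@H]1C(C)=C
A3 | alternative 2 | cis-fused 2,2-dichlorocyclobutanone across C4–C5 | CC[C@]14C=C(C)[C@@H](CC)[C@H](C(C)=O)[C@@]1(C)C(=O)C4(Cl)Cl
A4 | alternative 2 | trans-6-acetyl-5-ethyl cyclohexa-1,3-diene (1-methyl, 2-ethyl, 4-methyl) | CCC1=C(C)[C@@H](C(C)=O)[C@H](CC)C(C)=C1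
A5 | alternative 3 | trimethylsilyl ester of the target acid | CC[C@]1(/C=C(C)/C=C/c2ccccc2)C=C(C)[C@H]2[C@H](C)C=C(C)[C@@H]2[C@@]1(C)C(=O)O[Si](C)(C)C
A6 | alternative 3 | trans-fused δ-lactone with C7 methyl and (E)-trienyl chain (C4 either epimer) | O=C1O[C@](C)(/C=C(CC)/C=C(C)/C=C/c2ccccc2)[C@H]2[C@H](C)C=C(C)[C@@H]2C1C
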